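**Plan**

- Retrosynthesis: the last cut removes the four benzyl ethers and the bridge unsaturation; ring A of the resulting stilbene is then cut at C1–C2 (aldol) and C1–C6 (C-acylation). The remaining cuts are the bridge C=C (Knoevenagel–Doebner), the ring-B aryl–CH2 bond (Negishi), the two ring-A C2/C6–CH2Ar bonds (dianion alkylations) and the O–CH3 bond.
- Enabling feature: in ring A the run C2 (4-hydroxybenzyl), C3 (OMe), C4 (H), C5 (OH), C6 (4-hydroxybenzyl) is the C2–C6 stretch of a symmetrical 1,7-diarylheptane-3,5-dione. C1, with its two-carbon bridge to ring B, is a cinnamoyl carbonyl carbon, so the pentasubstituted arene is a folded 1,3,5-tricarbonyl chain.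
- Forward: acetylacetone is benzylated at both termini and converted into its only methyl enol ether; ring B is benzylated and extended to a cinnamoyl chloride; the halves are joined at C6–C1.
- Ring A is the only ring made; it closes last at C1–C2 and aromatizes, and the three 4-oxybenzyl rings and ring B are bought intact.
- Stereochemistry: the target has no stereocentre and no stereogenic double bond, so nothing is set. The labile centre of the acyclic precursor and the E styryl bond are erased; the E enol ether matters only for folding.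

Key step: step 10

Remark: the target is achiral, so the "single enantiomer" is simply the compound drawn; ring A is numbered C1 (CH2CH2 bridge), C2 and C6 (4-hydroxybenzyl), C3 (OMe), C4 (H), C5 (OH) throughout, and 2, 9 and 3-hydroxy-5-methoxybenzaldehyde (fallback only) are taken as commercial.

**Route**

Step 1
Reactants: 1 acetylacetone; 2 4-(benzyloxy)benzyl chloride
Product: 4 6-[4-(benzyloxy)phenyl]hexane-2,4-dione, via dilithium penta-1,3-diene-2,4-diolate 3 (not isolated)
Conditions: LDA (2.1 equiv), THF, 0 °C; then 2 (0.95 equiv), 0 → 25 °C; 1 M HCl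
Reagents that add atoms: none
Why: Hauser dianion alkylation, in which the terminal carbanion of 3 is by far the more nucleophilic site, so the benzylic chloride is taken up by SN2 at the methyl carbon and not at the central carbon, and a slight deficit of 2 guards against a second alkylation.

Step 2
Reactants: 4 6-[4-(benzyloxy)phenyl]hexane-2,4-dione; 2 4-(benzyloxy)benzyl chloride
Product: 6 1,7-bis[4-(benzyloxy)phenyl]heptane-3,5-dione, via dilithium 6-[4-(benzyloxy)phenyl]hexa-1,3-diene-2,4-diolate 5 (not isolated)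
Conditions: LDA (2.1 equiv), THF, −78 → 0 °C; then 2 (1.0 equiv), 0 → 25 °C; 1 M HCl
Reagents that add atoms: none
Why: Second Hauser dianion alkylation, in which the second deprotonation of a β-diketone takes place at the less substituted terminal carbon (methyl before methylene), so dianion 5 is alkylated at the remaining methyl group and the symmetrical diketone results.

Step 3
Reactants: 6 1,7-bis[4-(benzyloxy)phenyl]heptane-3,5-dione; 7 trimethyl orthoformate
Product: 8 (E)-1,7-bis[4-(benzyloxy)phenyl]-5-methoxyhept-4-en-3-one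
Conditions: HC(OMe)3 (4 equiv), p-TsOH·H2O (5 mol %), MeOH, 50 °C; then Et3N
Reagents that add atoms: none
Why: Acid-catalysed O-methylation of a β-diketone with an orthoester (ketalization, then loss of methanol) gives the vinylogous ester; because 6 is symmetrical only one constitutional isomer can form, and the reversible acid conditions should settle on the E isomer, in which the methoxy group is anti to the acyl group.

Step 4
Reactants: 9 3-bromo-5-hydroxybenzaldehyde
Product: 10 3-(benzyloxy)-5-bromobenzaldehyde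
Conditions: BnBr (1.1 equiv), K2CO3, DMF, 25 °C
Reagents that add atoms: benzyl bromide, BrCc1ccccc1
Why: Williamson ether synthesis, in which the phenoxide formed by carbonate is benzylated by SN2 while the aldehyde and the aryl bromide are inert.

Step 5
Reactants: 2 4-(benzyloxy)benzyl chloride
Product: 11 4-(benzyloxy)benzylzinc chloride (titrated THF solution, used directly)
Conditions: Zn dust (1.5 equiv), LiCl (1.5 equiv), THF, 25 °C
Reagents that add atoms: zinc, [Zn]
Why: Direct insertion of LiCl-activated zinc into the benzylic C–Cl bond gives the benzylic zinc chloride at room temperature with little Wurtz coupling and leaves the aryl benzyl ether untouched.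

Step 6
Reactants: 10 3-(benzyloxy)-5-bromobenzaldehyde; 11 4-(benzyloxy)benzylzinc chloride
Product: 12 3-(benzyloxy)-5-[4-(benzyloxy)benzyl]benzaldehyde
Conditions: Pd(OAc)2 (2 mol %), SPhos (4 mol %), THF, 25 °C, slow addition of 11 (1.2 equiv)
Reagents that add atoms: none
Why: Negishi sp3–sp2 coupling, in which oxidative addition of Pd(0)/SPhos into the aryl bromide and fast transmetalation with the benzylic zinc chloride should outpace uncatalysed addition of the organozinc to the formyl group, and a benzylic zinc has no β-hydrogen to eliminate.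

Step 7
Reactants: 12 3-(benzyloxy)-5-[4-(benzyloxy)benzyl]benzaldehyde; 13 malonic acid
Product: 15 (E)-3-{3-(benzyloxy)-5-[4-(benzyloxy)benzyl]phenyl}acrylic acid, via {3-(benzyloxy)-5-[4-(benzyloxy)benzyl]benzylidene}malonic acid 14 (not isolated)
Conditions: malonic acid (2 equiv), piperidine (0.1 equiv), pyridine, 100 °C; then cold aq. HCl
Reagents that add atoms: none
Why: Knoevenagel–Doebner condensation, in which the amine-catalysed condensation gives arylidenemalonic acid 14 and this decarboxylates in hot pyridine to the cinnamic acid with the thermodynamically preferred E geometry.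

Step 8
Reactants: 15 (E)-3-{3-(benzyloxy)-5-[4-(benzyloxy)benzyl]phenyl}acrylic acid
Product: 16 (E)-3-{3-(benzyloxy)-5-[4-(benzyloxy)benzyl]phenyl}acryloyl chloride (used crude after evaporation)
Conditions: (COCl)2 (1.3 equiv), DMF (cat.), CH2Cl2, 0 → 25 °C
Reagents that add atoms: oxalyl chloride, O=C(Cl)C(=O)Cl
Why: Vilsmeier-type activation with oxalyl chloride and catalytic DMF converts the acid into the acid chloride under cold, neutral conditions that leave the benzyl ethers and the E alkene untouched.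

Step 9
Reactants: 8 (E)-1,7-bis[4-(benzyloxy)phenyl]-5-methoxyhept-4-en-3-one; 16 (E)-3-{3-(benzyloxy)-5-[4-(benzyloxy)benzyl]phenyl}acryloyl chloride
Product: 18 (1E,6E)-4-[4-(benzyloxy)benzyl]-1-{3-(benzyloxy)-5-[4-(benzyloxy)benzyl]phenyl}-9-[4-(benzyloxy)phenyl]-7-methoxynona-1,6-diene-3,5-dione (racemic at the enolizable C4), via lithium (4E)-1,7-bis[4-(benzyloxy)phenyl]-5-methoxyhepta-2,4-dien-3-olate 17 (not isolated)
Conditions: 8 (2.0 equiv), LiHMDS (2.0 equiv), THF, −78 °C; then 16 (1.0 equiv), −78 → −40 °C; aq. NH4Cl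
Reagents that add atoms: none
Why: Kinetic deprotonation of a β-methoxy enone by a hindered amide takes place at the α′ methylene next to the ketone and not at the γ carbon, and lithium enolate 17 is C-acylated by the acid chloride (crossed Claisen-type acylation, as used for 4-pyranone precursors) to form the C6–C1 bond; the second equivalent of enolate absorbs the acidic proton of the product and returns 8 on work-up, and the new centre is labile, racemic and erased in step 10.

Step 10
Reactants: 18 (1E,6E)-4-[4-(benzyloxy)benzyl]-1-{3-(benzyloxy)-5-[4-(benzyloxy)benzyl]phenyl}-9-[4-(benzyloxy)phenyl]-7-methoxynona-1,6-diene-3,5-dione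
Product: 21 2,4-bis[4-(benzyloxy)benzyl]-3-{(E)-2-[3-(benzyloxy)-5-(4-(benzyloxy)benzyl)phenyl]ethenyl}-5-methoxyphenol, via 4,6-bis[4-(benzyloxy)benzyl]-5-{(E)-2-[3-(benzyloxy)-5-(4-(benzyloxy)benzyl)phenyl]ethenyl}-5-hydroxy-3-methoxycyclohex-2-en-1-one 19 (not isolated), via 2,4-bis[4-(benzyloxy)benzyl]-3-{(E)-2-[3-(benzyloxy)-5-(4-(benzyloxy)benzyl)phenyl]ethenyl}-5-methoxycyclohexa-2,5-dien-1-one 20 (not isolated)
Conditions: KOt-Bu (3.0 equiv), t-BuOH/THF (1:1), degassed, 25 → 65 °C; then 1 M HCl, 0 °C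
Reagents that add atoms: none
Why: tert-Butoxide first stores 18 as the diketonate at C6, and proton exchange in t-BuOH also populates the extended dienolate formed by removing a γ-hydrogen at future C2 of the vinylogous ester, the only anion in which the cinnamoyl ketone is a free electrophile; C2 adds to that ketone carbon (C1) to give aldol 19, hydroxide leaves by E1cB through the C6 hydrogen to give cross-conjugated dienone 20, and 20 tautomerizes to the phenoxide of 21, an irreversible sink that drains the earlier equilibria. The closest known reaction type is the base-induced aldol cycloaromatization of 1,3,5-triketones and their mono enol ethers to 5-substituted resorcinols, the laboratory counterpart of stilbene-synthase folding. Ring A, the only ring formed, closes at C1–C2 in a favoured 6-(enolendo)-exo-trig aldol. No stereocentre is created in the product, since the centres of 19 and 20 disappear on aromatization. The step needs a single cyclization mode and a single substituent pattern, and the substrate secures both: the cinnamoyl arm has no enolizable carbon, C4 is an enol-ether methine, C6 could close only a four-membered ring, the E enol ether holds C2 cis to C5 so that the chain can fold, and the methyl ether survives as the C3 methoxy group while the C5 ketone oxygen becomes the lone phenol. The competing O-cyclizations (oxa-Michael at the styryl carbon, addition–elimination to a 4-pyranone) are reversible under alkoxide conditions, and a hindered base with a potassium counter-ion limits retro-Claisen cleavage.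

Step 11
Reactants: 21 2,4-bis[4-(benzyloxy)benzyl]-3-{(E)-2-[3-(benzyloxy)-5-(4-(benzyloxy)benzyl)phenyl]ethenyl}-5-methoxyphenol
Product: 22 3-{2-[3-hydroxy-5-(4-hydroxybenzyl)phenyl]ethyl}-2,4-bis(4-hydroxybenzyl)-5-methoxyphenol (target)
Conditions: H2 (3 bar), 10% Pd/C, THF/MeOH (1:1), 25 °C
Reagents that add atoms: none
Why: Heterogeneous catalytic hydrogenation saturates the styryl double bond and hydrogenolyses the four benzylic C–O bonds of the aryl benzyl ethers, while the diarylmethane C–C bonds, the aryl methyl ether and the arenes are inert under these mild conditions.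

**Compound list**

1 | acetylacetone (pentane-2,4-dione) | CC(=O)CC(C)=O | starting material
2 | 4-(benzyloxy)benzyl chloride | ClCc1ccc(OCc2ccccc2)cc1 | starting material
3 | dilithium penta-1,3-diene-2,4-diolate (dianion of 1) | [Li+].[Li+].C=C([O-])/C=C(/C)[O-] | intermediate
4 | 6-[4-(benzyloxy)phenyl]hexane-2,4-dione | CC(=O)CC(=O)CCc1ccc(OCc2ccccc2)cc1 | intermediate
5 | dilithium 6-[4-(benzyloxy)phenyl]hexa-1,3-diene-2,4-diolate (dianion of 4) | [Li+].[Li+].C=C([O-])/C=C(/CCc1ccc(OCc2ccccc2)cc1)[O-] | intermediate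
6 | 1,7-bis[4-(benzyloxy)phenyl]heptane-3,5-dione | O=C(CCc1ccc(OCc2ccccc2)cc1)CC(=O)CCc1ccc(OCc2ccccc2)cc1 | intermediate
7 | trimethyl orthoformate | COC(OC)OC | starting material
8 | (E)-1,7-bis[4-(benzyloxy)phenyl]-5-methoxyhept-4-en-3-one | CO/C(CCc1ccc(OCc2ccccc2)cc1)=C/C(=O)CCc1ccc(OCc2ccccc2)cc1 | intermediate
9 | 3-bromo-5-hydroxybenzaldehyde | O=Cc1cc(O)cc(Br)c1 | starting material
10 | 3-(benzyloxy)-5-bromobenzaldehyde | O=Cc1cc(Br)cc(OCc2ccccc2)c1 | intermediate
11 | 4-(benzyloxy)benzylzinc chloride | Cl[Zn]Cc1ccc(OCc2ccccc2)cc1 | intermediate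
12 | 3-(benzyloxy)-5-[4-(benzyloxy)benzyl]benzaldehyde | O=Cc1cc(OCc2ccccc2)cc(Cc2ccc(OCc3ccccc3)cc2)c1 | intermediate
13 | malonic acid | OC(=O)CC(=O)O | starting material
14 | {3-(benzyloxy)-5-[4-(benzyloxy)benzyl]benzylidene}malonic acid | OC(=O)C(=Cc1cc(OCc2ccccc2)cc(Cc2ccc(OCc3ccccc3)cc2)c1)C(=O)O | intermediate
15 | (E)-3-{3-(benzyloxy)-5-[4-(benzyloxy)benzyl]phenyl}acrylic acid | OC(=O)/C=C/c1cc(OCc2ccccc2)cc(Cc2ccc(OCc3ccccc3)cc2)c1 | intermediate
16 | (E)-3-{3-(benzyloxy)-5-[4-(benzyloxy)benzyl]phenyl}acryloyl chloride | O=C(Cl)/C=C/c1cc(OCc2ccccc2)cc(Cc2ccc(OCc3ccccc3)cc2)c1 | intermediate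
17 | lithium (4E)-1,7-bis[4-(benzyloxy)phenyl]-5-methoxyhepta-2,4-dien-3-olate (enolate geometry without consequence) | [Li+].CO/C(CCc1ccc(OCc2ccccc2)cc1)=C/C([O-])=CCc1ccc(OCc2ccccc2)cc1 | intermediate
18 | (1E,6E)-4-[4-(benzyloxy)benzyl]-1-{3-(benzyloxy)-5-[4-(benzyloxy)benzyl]phenyl}-9-[4-(benzyloxy)phenyl]-7-methoxynona-1,6-diene-3,5-dione (racemic, labile C4) | CO/C(CCc1ccc(OCc2ccccc2)cc1)=C/C(=O)C(Cc1ccc(OCc2ccccc2)cc1)C(=O)/C=C/c1cc(OCc2ccccc2)cc(Cc2ccc(OCc3ccccc3)cc2)c1 | intermediate
19 | 4,6-bis[4-(benzyloxy)benzyl]-5-{(E)-2-[3-(benzyloxy)-5-(4-(benzyloxy)benzyl)phenyl]ethenyl}-5-hydroxy-3-methoxycyclohex-2-en-1-one (diastereomer mixture) | COC1=CC(=O)C(Cc2ccc(OCc3ccccc3)cc2)C(O)(/C=C/c2cc(OCc3ccccc3)cc(Cc3ccc(OCc4ccccc4)cc3)c2)C1Cc1ccc(OCc2ccccc2)cc1 | intermediate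
20 | 2,4-bis[4-(benzyloxy)benzyl]-3-{(E)-2-[3-(benzyloxy)-5-(4-(benzyloxy)benzyl)phenyl]ethenyl}-5-methoxycyclohexa-2,5-dien-1-one (racemic) | COC1=CC(=O)C(Cc2ccc(OCc3ccccc3)cc2)=C(/C=C/c2cc(OCc3ccccc3)cc(Cc3ccc(OCc4ccccc4)cc3)c2)C1Cc1ccc(OCc2ccccc2)cc1 | intermediate
21 | 2,4-bis[4-(benzyloxy)benzyl]-3-{(E)-2-[3-(benzyloxy)-5-(4-(benzyloxy)benzyl)phenyl]ethenyl}-5-methoxyphenol | COc1cc(O)c(Cc2ccc(OCc3ccccc3)cc2)c(/C=C/c2cc(OCc3ccccc3)cc(Cc3ccc(OCc4ccccc4)cc3)c2)c1Cc1ccc(OCc2ccccc2)cc1 | intermediate
22 | 3-{2-[3-hydroxy-5-(4-hydroxybenzyl)phenyl]ethyl}-2,4-bis(4-hydroxybenzyl)-5-methoxyphenol (CNP0204120.0) | COc1cc(O)c(Cc2ccc(O)cc2)c(CCc2cc(O)cc(Cc3ccc(O)cc3)c2)c1Cc1ccc(O)cc1 | target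

**Summary**

Total step count: 11 steps.
Longest linear sequence: 7 steps (steps 4, 6, 7, 8, 9, 10, 11 from 9; the same length from 2 through step 5).

**Steps most likely to fail**

1. Step 10 (cycloaromatization). The anion may rest as the unreactive C6 diketonate and leak away by O-cyclization with loss of methoxide, or by retro-Claisen cleavage, faster than C2 adds to the hindered C1 ketone. Fallback: ring A is not folded but bought and dressed by cross-coupling and olefination. It sets out from aldehyde 12 (and uses zinc reagent 11) and comes back to the route at target 22.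
 - Ring-B arm: aldehyde 12 is reduced (NaBH4, THF/MeOH, 0 °C) to {3-(benzyloxy)-5-[4-(benzyloxy)benzyl]phenyl}methanol F1. This is converted (PBr3, CH2Cl2, 0 °C) into 1-(benzyloxy)-3-[4-(benzyloxy)benzyl]-5-(bromomethyl)benzene F2. Heating with triethyl phosphite (Michaelis–Arbuzov, 130 °C) gives diethyl {3-(benzyloxy)-5-[4-(benzyloxy)benzyl]benzyl}phosphonate F3.
 - Ring-A piece: commercial 3-hydroxy-5-methoxybenzaldehyde is benzylated (BnBr, K2CO3, DMF) to 3-(benzyloxy)-5-methoxybenzaldehyde F4. Dibromination at the two positions that are ortho to the formyl group and para to an alkoxy group (NBS, 2.1 equiv, MeCN) gives 3-(benzyloxy)-2,6-dibromo-5-methoxybenzaldehyde F5. Double Negishi coupling with 11 (2.5 equiv, Pd(OAc)2/SPhos, THF) gives 3-(benzyloxy)-2,6-bis[4-(benzyloxy)benzyl]-5-methoxybenzaldehyde F6.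
 - Union: Horner–Wadsworth–Emmons olefination of F6 with the anion of F3 (KOt-Bu, THF, 0 → 25 °C) should give 1-(benzyloxy)-2,4-bis[4-(benzyloxy)benzyl]-3-{(E)-2-[3-(benzyloxy)-5-(4-(benzyloxy)benzyl)phenyl]ethenyl}-5-methoxybenzene F7. Hydrogenation of F7 under the conditions of step 11 saturates the alkene, removes all five benzyl groups and gives 22.

2. Step 9 (C-acylation). The hindered secondary enolate may be acylated on oxygen, or proton transfer from the acidic product may stall the reaction. Fallback: aldol addition followed by oxidation in place of acylation. It sets out from 12 and 8 and comes back at 18. Wittig homologation of 12 with (triphenylphosphoranylidene)acetaldehyde (toluene, 80 °C) should give (E)-3-{3-(benzyloxy)-5-[4-(benzyloxy)benzyl]phenyl}acrylaldehyde F8. Lithium enolate 17 (from 8, LDA, THF, −78 °C) should add 1,2 to F8 to give (1E,6E)-4-[4-(benzyloxy)benzyl]-1-{3-(benzyloxy)-5-[4-(benzyloxy)benzyl]phenyl}-9-[4-(benzyloxy)phenyl]-3-hydroxy-7-methoxynona-1,6-dien-5-one F9 as a diastereomer mixture whose centres are erased later. Dess–Martin oxidation of F9 (CH2Cl2, 0 → 25 °C) gives 18.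

3. Step 6 (Negishi coupling). The benzylic zinc reagent may add to the formyl group or homocouple before transmetalation. Fallback: reversed polarity, an sp2–sp3 Suzuki–Miyaura coupling with no carbonyl-reactive organometallic. It sets out from 10 and 2 and comes back at 12. Miyaura borylation of 10 (B2pin2, Pd(dppf)Cl2, KOAc, dioxane, 90 °C) gives 3-(benzyloxy)-5-(4,4,5,5-tetramethyl-1,3,2-dioxaborolan-2-yl)benzaldehyde F10. Coupling of F10 with benzylic chloride 2 (Pd(dppf)Cl2, K2CO3, dioxane/H2O, 80 °C) gives 12.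

Further compounds
F1 | step 10 | {3-(benzyloxy)-5-[4-(benzyloxy)benzyl]phenyl}methanol | OCc1cc(OCc2ccccc2)cc(Cc2ccc(OCc3ccccc3)cc2)c1
F2 | step 10 | 1-(benzyloxy)-3-[4-(benzyloxy)benzyl]-5-(bromomethyl)benzene | BrCc1cc(OCc2ccccc2)cc(Cc2ccc(OCc3ccccc3)cc2)c1
F3 | step 10 | diethyl {3-(benzyloxy)-5-[4-(benzyloxy)benzyl]benzyl}phosphonate | CCOP(=O)(OCC)Cc1cc(OCc2ccccc2)cc(Cc2ccc(OCc3ccccc3)cc2)c1
F4 | step 10 | 3-(benzyloxy)-5-methoxybenzaldehyde | COc1cc(C=O)cc(OCc2ccccc2)c1
F5 | step 10 | 3-(benzyloxy)-2,6-dibromo-5-methoxybenzaldehyde | COc1cc(OCc2ccccc2)c(Br)c(C=O)c1Br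
F6 | step 10 | 3-(benzyloxy)-2,6-bis[4-(benzyloxy)benzyl]-5-methoxybenzaldehyde | COc1cc(OCc2ccccc2)c(Cc2ccc(OCc3ccccc3)cc2)c(C=O)c1Cc1ccc(OCc2ccccc2)cc1
F7 | step 10 | 1-(benzyloxy)-2,4-bis[4-(benzyloxy)benzyl]-3-{(E)-2-[3-(benzyloxy)-5-(4-(benzyloxy)benzyl)phenyl]ethenyl}-5-methoxybenzene | COc1cc(OCc2ccccc2)c(Cc2ccc(OCc3ccccc3)cc2)c(/C=C/c2cc(OCc3ccccc3)cc(Cc3ccc(OCc4ccccc4)cc3)c2)c1Cc1ccc(OCc2ccccc2)cc1
F8 | step 9 | (E)-3-{3-(benzyloxy)-5-[4-(benzyloxy)benzyl]phenyl}acrylaldehyde | O=C/C=C/c1cc(OCc2ccccc2)cc(Cc2ccc(OCc3ccccc3)cc2)c1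
F9 | step 9 | (1E,6E)-4-[4-(benzyloxy)benzyl]-1-{3-(benzyloxy)-5-[4-(benzyloxy)benzyl]phenyl}-9-[4-(benzyloxy)phenyl]-3-hydroxy-7-methoxynona-1,6-dien-5-one (diastereomer mixture) | CO/C(CCc1ccc(OCc2ccccc2)cc1)=C/C(=O)C(Cc1ccc(OCc2ccccc2)cc1)C(O)/C=C/c1cc(OCc2ccccc2)cc(Cc2ccc(OCc3ccccc3)cc2)c1
F10 | step 6 | 3-(benzyloxy)-5-(4,4,5,5-tetramethyl-1,3,2-dioxaborolan-2-yl)benzaldehyde | O=Cc1cc(OCc2ccccc2)cc(B2OC(C)(C)C(C)(C)O2)c1
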